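Do not read the start ratio of binding to dimer formation, 25.8 in flask north-east, as a loss of 3.88 % to homo dimer. This bench rule counts the forward step of binding alone. Find its border with a ratio of given constants: complex A falls apart at 400 s⁻¹ and turns over at 310 s⁻¹, which is a ratio of 1.29, so 43.7 % of bindings go on to target. The rule has therefore left its ground.

Here enzyme binds starting material and releases target, second substrate competes for the enzyme through complex B, target destroys enzyme, and two starting material join as homo dimer.

    starting material + enzyme ⇌ complex A (K1 = 150 M⁻¹, k1 = 60000 M⁻¹ s⁻¹)
    complex A → enzyme + target (k2 = 310 s⁻¹)
    second substrate + enzyme ⇌ complex B (K3 = 23 M⁻¹, k3 = 39000 M⁻¹ s⁻¹)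
    complex B → enzyme + second product (k4 = 140 s⁻¹)
    enzyme + target → spent catalyst (k5 = 2.0 M⁻¹ s⁻¹)
    2 starting material → homo dimer (k6 = 0.64 M⁻¹ s⁻¹)

| flask | starting material | second substrate | enzyme | time | remark |
|---|---|---|---|---|---|
| west | 20 mM (fed, over 15 s) | 10.0 mM | 11 µM | 25 s | all else is in the flask from the start; the feed brings no volume worth counting |
| north-east | 20 mM | 10.0 mM | 11 µM | 25 s | everything together at the start |
| south-east | 20 mM | 10.0 mM (fed, over 15 s) | 11 µM | 25 s | all else is in the flask from the start; the feed brings no volume worth counting |

- the flask that comes out highest in amount of target, in percent of the starting material charged, or "all alike" when all lie within 1.5 percentage points (west / north-east / south-east / all alike)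
- target at the end, in percent of the starting material charged, west
- target at the end, in percent of the starting material charged, north-east
- target at the end, in percent of the starting material charged, south-east

- percent here means starting material units held: one homo dimer counts as two
- a step written with two of one species runs at k times the square of its concentration and takes two of it each time
- run time (west): 25 s

So compute the correction, not the whole flask. Hold the enzyme and the second substrate at their charges; that is my assumption. The enzyme then has a top rate of 3.41 mM s⁻¹, and its half-speed level (the Michaelis constant, stretched by the competition) is 14.3 mM. At the charge, the enzyme path runs at 1.99 mM s⁻¹ and the dimer path at 0.512 mM s⁻¹. The dimer path over the enzyme path falls as c(starting material) falls. Average that ratio over c(starting material) from the charge down to zero, and you have the dimer share, the part of the charge lost to homo dimer: 10.4 %. In this reckoning, with the other charges held, it goes inversely with the enzyme. My reckoning puts flask north-east near 89.6 % target. Removing the competition gives 9.45 %, a difference of 0.95 percentage points, so I expect flask south-east close to flask north-east. For flask west I commit to no number.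

The forecast gave 89.3 % for west, 89.4 % for north-east and 89.8 % for south-east, hence all alike, holding that “feeding the second substrate only slightly eases competition early on”.

The simulation gives 89.9 % for west, 89.3 % for north-east and 89.9 % for south-east, so all alike.

Read these like targets as different splits: at 25.0 s, flask west holds 3.55 % homo dimer and 6.53 % free starting material, while flask south-east holds 8.56 % and 1.52 %. Flask north-east holds 9.09 % homo dimer, against a dimer share of 10.4 %. Now take the neighbour, the north-east recipe with 0.044 mM of enzyme. The half-speed level stays, the top rate grows by a factor of 4.00, and the share becomes 2.60 %. That neighbour ends with 2.49 % homo dimer and 97.4 % target.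

The rate constants belong to no real substance; the rest is arithmetic.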